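## Analysis of the target

The target is a flavonolignan of the 8-O-4' type. A 5,7-dihydroxychromen-4-one (rings A and C) carries a 3',5'-dimethoxy-4'-oxyphenyl ring B, and the 4'-oxygen of ring B is bonded to C8 of a three-carbon chain C7–C8–C9. C7 is a benzylic secondary carbinol attached to C1 of ring D (4-hydroxy-3-methoxyphenyl, the guaiacyl ring), and C9 is a primary carbon carrying the only acetate. The two stereocentres are adjacent, C7 (R) and C8 (S). This is the erythro relationship: the C7 hydroxyl and the C8 aryloxy group are anti when ring D–C7–C8–C9 is drawn as a zigzag. There is no other stereo element. The sensitive groups are: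
- the C7 carbinol, para to a ring D oxygen, which ionises under acid and can be hydrogenolysed;
- the primary acetate, which is saponified or migrates to O7 under base;
- the chromone, which is attacked by hydride, organometallics and strong nucleophiles;
- three free phenols.

The synthesis is hard for four reasons: the ether joins a secondary carbon to an oxygen flanked by two methoxy groups; relative and absolute configuration at C7/C8 must be controlled; O7 must be told apart from O9; and the benzylic carbinol must survive construction of ring C. The strategy rests on one feature: C7 is bonded directly to C1 of ring D and is flanked by C8, which carries the ring B aryloxy group. The ring D–C7 bond can therefore be made by adding a ring D aryl metal to a C7 aldehyde, with the C8 centre deciding the face.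

## Retrosynthetic reasoning

**End game.** Target 22 is traced back to its tribenzyl ether 21 by turning the three phenolic O–H bonds into O–benzyl bonds. The acetate excludes base and the C7 carbinol excludes acid, so the last step must be neutral, and hydrogenolysis of aryl benzyl ethers is. The acetate of 21 is cut at the acyl–O9 bond to give diol 20. Acylating before the phenols are freed leaves only two hydroxyls to compete, one primary and one hindered secondary. Diol 20 comes from the bis-silyl ether 19 by desilylation.

**Ring C.** Ring C of 19 is opened at the O1–C2 bond, with removal of the C2=C3 unsaturation, to give the 2'-hydroxychalcone 17. Cutting the enone double bond of 17 gives aldehyde 13 (ring B with the whole chain and ring D) and acetophenone 15 (ring A), which comes from 14. The chromone is thus the last ring built, because it would not survive the hydride and organomagnesium steps of the chain. The forward steps are an aldol condensation in alcoholic hydroxide and an oxidative cyclisation, so O7 and O9 must carry base-stable groups that come off together: a tert-butyldimethylsilyl ether at O7 and a triisopropylsilyl ether at O9.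

**Adjusting ring B and O7.** Aldehyde 13 is traced to hydroxy aldehyde 12 by removing the O7 silyl group, and 12 to dioxolane 11 by masking the ring B aldehyde. The mask is needed as long as an organometallic reagent is in play. It is taken off before O7 is silylated because a silyl triflate would attack the acetal.

**Key disconnection.** In 11 the bond between C1 of ring D and C7 is cut, giving aldehyde 10 and aryl Grignard reagent 8.
- It is the only C–C bond of the chain whose scission gives a plain aryl nucleophile and an electrophile that already holds the hindered ether and the C8 stereocentre.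
- Cutting C7–C8 would need an aryloxyacetate enolate and would create two centres at once.
- Cutting C8–O late would need substitution at a hindered secondary carbon next to a benzylic carbinol.
- The gain is that C7 is created under 1,2-induction from C8. The forward reaction must deliver the aryl group to the Re face of (S)-10 through the non-chelated Felkin–Anh arrangement and must not epimerise C8.

**The aldehyde.** Aldehyde 10 is traced to ester 6, its storable and configurationally robust form. Ester 6 is cut at the C8–O(aryl) bond into hydroxy ester 3 and phenol 5.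
- At this stage C8 is alpha to an ester, the best position for SN2 attack by a hindered phenoxide.
- The Mitsunobu reaction inverts, so the (R) centre of chiral-pool ester 1 becomes (S)-C8.
- Hydroxy ester 3 comes from 1 through diol 2 by acetonide removal and primary silylation.
- The O9 group is a triisopropylsilyl rather than a tert-butyldiphenylsilyl ether. It is as bulky and as poor a ligand for magnesium, but it resists alcoholic hydroxide better.
- Phenol 5 comes from syringaldehyde 4, and Grignard reagent 8 from bromide 7.

## Alternatives that were turned down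

**Alternative 1:** The C4'–O bond of ring B is cut. The forward key step would be a C–O coupling under zerovalent palladium catalysis (Pd2(dba)3, the biaryl phosphine RockPhos, Cs2CO3). The C8 hydroxyl of the erythro triol, held as its C7,C9-acetonide A2, would couple with the 4'-bromoflavone A3 to give ether A1.
- For it: it is the most convergent plan. The flavone is built from robust materials away from the side chain. The stereocentres come from a small isolated diol. The trans-disubstituted dioxane of A2 would let the erythro assignment be checked.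
- Against it: the arylpalladium species from A3 has two methoxy groups ortho to the metal, and the alkoxide of A2 is secondary, ring-bound and next to an aryl-bearing carbon. Alkoxide binding is slowed by this double hindrance. The palladium alkoxide also has a C8 hydrogen that can be lost by beta-hydride elimination, which would reduce A3 and oxidise A2 to a ketone, destroying C8. Carbonate at elevated temperature is not innocent toward a chromone. A2 needs its own enantioselective synthesis.
- Comparison: this alternative is stronger on convergence and keeps the benzylic carbinol away from the flavone-forming steps. The chosen strategy makes the same hindered C–O bond first, by SN2 at an ester-activated carbon of a small molecule, where a poor result costs little.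

**Alternative 2:** The C7–O bond is cut, and the hydroxyl is introduced last by oxidation of the C7 methylene of the deoxy compound A5. The forward key step would be an anodic two-electron oxidation (carbon anode, LiClO4, wet acetonitrile). The C7 cation would be captured by the carbonyl oxygen of the C9 acetate in a six-membered 1,3-dioxan-2-ylium ion, and water would open this ion to the hydroxy acetate A4.
- For it: it is the shortest route on paper. A5 has only the C8 stereocentre and needs no carbonyl addition. The acetate serves as directing group and as final substituent. The cyclic cation should prefer aryl and aryloxy trans, which corresponds to erythro.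
- Against it: the anode must select ring D among four electron-rich arenes, and C7–H among the benzylic C–H bonds of the benzyl ethers. The C7 cation sits next to C8–H and C8–OAr, so proton loss to an enol ether or ether cleavage competes with capture. The ortho acid formed on hydrolysis can collapse to the O7 acetate as readily as to the O9 acetate. Stereocontrol rests on a conformational preference only.
- Comparison: this alternative wins on step count. It asks for three selectivities (site, acyl position, diastereomer) in one late step. The chosen route asks for one, early, with a way to recycle the wrong isomer.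

**Alternative 3:** The C7–C8 bond is cut. The forward key step would be an anti-glycolate aldol: the magnesium enolate of the N-(aryloxyacetyl)oxazolidinone A7 (MgCl2, Et3N, Me3SiCl) adds to 4-benzyloxy-3-methoxybenzaldehyde A8. The product is the anti adduct A6, which is erythro after loss of the silyl group on work-up, with both stereocentres set.
- For it: it is convergent. Both centres are set in one catalytic step under control of the auxiliary, not of a fragile aldehyde. A8 is aromatic and non-enolisable, the best aldehyde class for this aldol, and is a commercial compound.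
- Against it: A7 offers magnesium further donor sites (the ring B methoxy groups, the aryloxy oxygen, the chromone carbonyl). Enolate geometry and the balance between open and chelated transition states are therefore uncertain for an alpha-aryloxy imide, and so is the anti selectivity. The electron-rich aldehyde makes the aldol reversible. Afterwards the imide must be reduced to the C9 alcohol by hydride with the chromone already present, and the chromone is a competing acceptor.
- Comparison: this alternative is at least as strong on convergence and on control of absolute configuration. The chosen strategy offers a stereochemical model with a single controlling element (C8), and an end game with no hydride step once ring C exists.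

Key step: step 7

Remark: the chain is numbered C7 (benzylic carbinol), C8 (aryloxy carbon) and C9 (acetoxymethyl), rings A and C form the chromone, ring B is the dimethoxyphenyl ring and ring D the guaiacyl ring; compounds 1, 4, 7 and 14 are assumed to be purchased.

## Route

Step 1
Reactants: 1 methyl (R)-2,2-dimethyl-1,3-dioxolane-4-carboxylate
Product: 2 methyl (R)-2,3-dihydroxypropanoate
Conditions: Dowex 50W-X8 (H+ form), MeOH, rt
Reagents that add atoms: none
Why: Acid-catalysed acetal exchange with methanol frees the diol; the stereocentre is not touched and no base is present, so the (R) configuration should be kept.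

Step 2
Reactants: 2 methyl (R)-2,3-dihydroxypropanoate
Product: 3 methyl (R)-2-hydroxy-3-[(triisopropylsilyl)oxy]propanoate
Conditions: TIPSCl (1.05 equiv), imidazole, CH2Cl2, 0 °C to rt
Reagents that add atoms: triisopropylsilyl chloride, CC(C)[Si](Cl)(C(C)C)C(C)C
Why: Silylation of a 1,2-diol with a bulky silyl chloride is selective for the primary hydroxyl; the secondary hydroxyl, hindered and deactivated by the ester, stays free for the etherification.

Step 3
Reactants: 4 syringaldehyde (4-hydroxy-3,5-dimethoxybenzaldehyde)
Product: 5 4-(1,3-dioxolan-2-yl)-2,6-dimethoxyphenol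
Conditions: HOCH2CH2OH, p-TsOH (cat.), toluene, reflux, Dean–Stark; NaHCO3 work-up
Reagents that add atoms: ethylene glycol, OCCO
Why: Acid-catalysed acetalisation driven by azeotropic removal of water; the dioxolane masks the aldehyde against hydride and Grignard reagents and leaves the phenol free, and the product is kept over a trace of base because it is acid-labile.

Step 4
Reactants: 3 methyl (R)-2-hydroxy-3-[(triisopropylsilyl)oxy]propanoate; 5 4-(1,3-dioxolan-2-yl)-2,6-dimethoxyphenol
Product: 6 methyl (S)-2-[4-(1,3-dioxolan-2-yl)-2,6-dimethoxyphenoxy]-3-[(triisopropylsilyl)oxy]propanoate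
Conditions: PPh3, DIAD, THF, 0 °C to rt
Reagents that add atoms: none
Why: Mitsunobu etherification: the phenoxide of 5 displaces the activated C8–O bond in an SN2 step that the adjacent ester makes easy. Inversion turns (R) into (S), the C8 configuration of the target, and the neutral medium leaves the acetal and silyl ether alone.

Step 5
Reactants: 7 1-(benzyloxy)-4-bromo-2-methoxybenzene
Product: 8 4-(benzyloxy)-3-methoxyphenylmagnesium bromide (THF solution, used directly)
Conditions: Mg turnings, I2 (one crystal), THF, 40 °C then rt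
Reagents that add atoms: magnesium, [Mg]
Why: Direct magnesium insertion into an aryl bromide is standard Grignard formation; the benzyl and methyl ethers are inert.

Step 6
Reactants: 6 methyl (S)-2-[4-(1,3-dioxolan-2-yl)-2,6-dimethoxyphenoxy]-3-[(triisopropylsilyl)oxy]propanoate
Product: 10 (S)-2-[4-(1,3-dioxolan-2-yl)-2,6-dimethoxyphenoxy]-3-[(triisopropylsilyl)oxy]propanal, via diisobutylaluminium hemiacetal 9 (not isolated)
Conditions: ((CH3)2CHCH2)2AlH (1.1 equiv), CH2Cl2, −78 °C; MeOH, then aq. KNaC4H4O6
Reagents that add atoms: none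
Why: Partial reduction of an ester: at −78 °C the tetrahedral intermediate 9, held by coordination to the neighbouring aryloxy oxygen, does not collapse until the quench, so the aldehyde appears only on work-up. The C8 hydrogen of 10 is acidic, so the aldehyde is not stored and goes straight into step 7.

Step 7
Reactants: 10 (S)-2-[4-(1,3-dioxolan-2-yl)-2,6-dimethoxyphenoxy]-3-[(triisopropylsilyl)oxy]propanal; 8 4-(benzyloxy)-3-methoxyphenylmagnesium bromide
Product: 11 (1R,2S)-1-[4-(benzyloxy)-3-methoxyphenyl]-2-[4-(1,3-dioxolan-2-yl)-2,6-dimethoxyphenoxy]-3-[(triisopropylsilyl)oxy]propan-1-ol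
Conditions: 8 (1.5 equiv), THF, −78 °C to −40 °C; aq. NH4Cl
Reagents that add atoms: none
Why: Polar 1,2-addition of the aryl Grignard reagent to the aldehyde forms the bond from C1 of ring D to C7 and the C7 stereocentre; no ring is closed. The closest known reaction type is the Felkin–Anh-selective addition of aryl- and alkylmagnesium or -titanium reagents to alpha-alkoxy and alpha-aryloxy aldehydes such as protected glyceraldehyde and O-aryl lactaldehydes. In the reactive conformer the C8–O(aryl) bond, the best sigma* acceptor, stands perpendicular to the carbonyl plane and anti to the nucleophile, and the aryl group follows the Bürgi–Dunitz path past the C8 hydrogen, not past the silyloxymethyl group. This is attack on the Re face of the (S)-aldehyde and should give the (7R) alcohol, that is 7,8-anti or erythro, so C7 is controlled by the existing C8 centre through 1,2-induction. The step needs facial selectivity and retention of configuration at C8. A chelated transition state would lead to the threo isomer; it is disfavoured because the aryloxy oxygen is a weak donor (its lone pair is delocalised into ring B and it is flanked by two methoxy groups), the triisopropylsilyl ether does not coordinate, and THF saturates magnesium. The low temperature and the low basicity of an aryl Grignard reagent should keep enolisation of 10 slow relative to addition. The dioxolane and the silyl and benzyl ethers are inert to the reagent.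

Step 8
Reactants: 11 (1R,2S)-1-[4-(benzyloxy)-3-methoxyphenyl]-2-[4-(1,3-dioxolan-2-yl)-2,6-dimethoxyphenoxy]-3-[(triisopropylsilyl)oxy]propan-1-ol
Product: 12 4-{[(1R,2S)-1-[4-(benzyloxy)-3-methoxyphenyl]-1-hydroxy-3-[(triisopropylsilyl)oxy]propan-2-yl]oxy}-3,5-dimethoxybenzaldehyde
Conditions: PPTS (cat.), acetone/H2O (10:1), rt
Reagents that add atoms: water, O
Why: Acetal hydrolysis: the dioxolane of an electron-rich benzaldehyde opens through an oxocarbenium ion stabilised by the para oxygen. The acid is too weak to ionise the C7 carbinol or to cleave the triisopropylsilyl ether.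

Step 9
Reactants: 12 4-{[(1R,2S)-1-[4-(benzyloxy)-3-methoxyphenyl]-1-hydroxy-3-[(triisopropylsilyl)oxy]propan-2-yl]oxy}-3,5-dimethoxybenzaldehyde
Product: 13 4-{[(1R,2S)-1-[4-(benzyloxy)-3-methoxyphenyl]-1-[(tert-butyldimethylsilyl)oxy]-3-[(triisopropylsilyl)oxy]propan-2-yl]oxy}-3,5-dimethoxybenzaldehyde
Conditions: TBSOTf, 2,6-lutidine, CH2Cl2, −78 to 0 °C
Reagents that add atoms: tert-butyldimethylsilyl trifluoromethanesulfonate, CC(C)(C)[Si](C)(C)OS(=O)(=O)C(F)(F)F
Why: Silylation of a hindered secondary alcohol with a silyl triflate and a hindered base; the non-enolisable aldehyde is not affected. The cap protects C7–OH from oxidation and keeps its alkoxide from attacking C8 in the basic and oxidative steps that follow.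

Step 10
Reactants: 14 2',4',6'-trihydroxyacetophenone
Product: 15 1-[2,4-bis(benzyloxy)-6-hydroxyphenyl]ethan-1-one
Conditions: BnBr (2.1 equiv), K2CO3, DMF, rt
Reagents that add atoms: benzyl bromide, BrCc1ccccc1
Why: Williamson etherification: the 4'-hydroxyl and one of the two equivalent ortho hydroxyls are alkylated. The remaining ortho hydroxyl is held in a hydrogen bond to the acetyl carbonyl and stays free for the later ring closure.

Step 11
Reactants: 13 4-{[(1R,2S)-1-[4-(benzyloxy)-3-methoxyphenyl]-1-[(tert-butyldimethylsilyl)oxy]-3-[(triisopropylsilyl)oxy]propan-2-yl]oxy}-3,5-dimethoxybenzaldehyde; 15 1-[2,4-bis(benzyloxy)-6-hydroxyphenyl]ethan-1-one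
Product: 17 (E)-1-[2,4-bis(benzyloxy)-6-hydroxyphenyl]-3-(4-{[(1R,2S)-1-[4-(benzyloxy)-3-methoxyphenyl]-1-[(tert-butyldimethylsilyl)oxy]-3-[(triisopropylsilyl)oxy]propan-2-yl]oxy}-3,5-dimethoxyphenyl)prop-2-en-1-one, via aldol adduct 16 (not isolated)
Conditions: KOH (50% aq.), EtOH/THF, 0 °C to rt; AcOH to pH 6
Reagents that add atoms: none
Why: Claisen–Schmidt condensation: the enolate of 15 adds to the non-enolisable aldehyde 13 and aldol 16 loses water by an E1cB path to the (E)-enone. C7 and C8 carry no acidic hydrogen, and alkyl tert-butyldimethylsilyl and triisopropylsilyl ethers withstand alcoholic hydroxide at room temperature.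

Step 12
Reactants: 17 (E)-1-[2,4-bis(benzyloxy)-6-hydroxyphenyl]-3-(4-{[(1R,2S)-1-[4-(benzyloxy)-3-methoxyphenyl]-1-[(tert-butyldimethylsilyl)oxy]-3-[(triisopropylsilyl)oxy]propan-2-yl]oxy}-3,5-dimethoxyphenyl)prop-2-en-1-one
Product: 19 5,7-bis(benzyloxy)-2-(4-{[(1R,2S)-1-[4-(benzyloxy)-3-methoxyphenyl]-1-[(tert-butyldimethylsilyl)oxy]-3-[(triisopropylsilyl)oxy]propan-2-yl]oxy}-3,5-dimethoxyphenyl)-4H-chromen-4-one, via flavanone 18 (not isolated)
Conditions: I2 (10 mol%), DMSO, 120 °C; aq. Na2S2O3
Reagents that add atoms: none
Why: Oxidative cyclisation of a 2'-hydroxychalcone: oxa-Michael addition of the phenol gives flavanone 18, which is iodinated alpha to the ketone and loses HI. DMSO reoxidises HI to I2, so only a catalytic amount of acid is present at any time.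

Step 13
Reactants: 19 5,7-bis(benzyloxy)-2-(4-{[(1R,2S)-1-[4-(benzyloxy)-3-methoxyphenyl]-1-[(tert-butyldimethylsilyl)oxy]-3-[(triisopropylsilyl)oxy]propan-2-yl]oxy}-3,5-dimethoxyphenyl)-4H-chromen-4-one
Product: 20 5,7-bis(benzyloxy)-2-(4-{[(1R,2S)-1-[4-(benzyloxy)-3-methoxyphenyl]-1,3-dihydroxypropan-2-yl]oxy}-3,5-dimethoxyphenyl)-4H-chromen-4-one
Conditions: TBAF, AcOH (1:1), THF, rt to 40 °C
Reagents that add atoms: none
Why: Fluoride cleaves both silyl ethers through Si–F bond formation. The acetic acid buffer keeps the C7 alkoxide from displacing the aryloxide at C8 and spares the chromone from base.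

Step 14
Reactants: 20 5,7-bis(benzyloxy)-2-(4-{[(1R,2S)-1-[4-(benzyloxy)-3-methoxyphenyl]-1,3-dihydroxypropan-2-yl]oxy}-3,5-dimethoxyphenyl)-4H-chromen-4-one
Product: 21 (2S,3R)-3-[4-(benzyloxy)-3-methoxyphenyl]-2-{4-[5,7-bis(benzyloxy)-4-oxo-4H-chromen-2-yl]-2,6-dimethoxyphenoxy}-3-hydroxypropyl acetate
Conditions: AcCl (1.1 equiv), 2,4,6-collidine, CH2Cl2, −78 °C
Reagents that add atoms: acetyl chloride, CC(Cl)=O
Why: Kinetically controlled acylation: with a hindered base at low temperature the primary C9 hydroxyl reacts far faster than the C7 hydroxyl, which is flanked by ring D and the C8 aryloxy group. No phenol is free at this stage.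

Step 15
Reactants: 21 (2S,3R)-3-[4-(benzyloxy)-3-methoxyphenyl]-2-{4-[5,7-bis(benzyloxy)-4-oxo-4H-chromen-2-yl]-2,6-dimethoxyphenoxy}-3-hydroxypropyl acetate
Product: 22 (2S,3R)-2-[4-(5,7-dihydroxy-4-oxo-4H-chromen-2-yl)-2,6-dimethoxyphenoxy]-3-hydroxy-3-(4-hydroxy-3-methoxyphenyl)propyl acetate (CNP0157817.1)
Conditions: H2 (1 atm), 10% Pd/C, EtOAc/THF, rt
Reagents that add atoms: none
Why: Hydrogenolysis of the three aryl benzyl ethers under neutral conditions; the acetate, the alkyl aryl ether at C8 and the chromone are inert. Without acid the secondary benzylic C7–OH is cleaved much more slowly than O-benzyl groups, so the reaction is stopped after three equivalents of hydrogen are taken up.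

## Compound list

1 | methyl (R)-2,2-dimethyl-1,3-dioxolane-4-carboxylate | COC(=O)[C@H]1COC(C)(C)O1 | starting material
2 | methyl (R)-2,3-dihydroxypropanoate | COC(=O)[C@H](O)CO | intermediate
3 | methyl (R)-2-hydroxy-3-[(triisopropylsilyl)oxy]propanoate | COC(=O)[C@H](O)CO[Si](C(C)C)(C(C)C)C(C)C | intermediate
4 | syringaldehyde (4-hydroxy-3,5-dimethoxybenzaldehyde) | COc1cc(C=O)cc(OC)c1O | starting material
5 | 4-(1,3-dioxolan-2-yl)-2,6-dimethoxyphenol | COc1cc(C2OCCO2)cc(OC)c1O | intermediate
6 | methyl (S)-2-[4-(1,3-dioxolan-2-yl)-2,6-dimethoxyphenoxy]-3-[(triisopropylsilyl)oxy]propanoate | COC(=O)[C@@H](Oc1c(OC)cc(C2OCCO2)cc1OC)CO[Si](C(C)C)(C(C)C)C(C)C | intermediate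
7 | 1-(benzyloxy)-4-bromo-2-methoxybenzene | COc1cc(Br)ccc1OCc1ccccc1 | starting material
8 | 4-(benzyloxy)-3-methoxyphenylmagnesium bromide | COc1cc([Mg]Br)ccc1OCc1ccccc1 | intermediate
9 | diisobutylaluminium hemiacetal of 6 (formed in the flask, not isolated; hemiacetal carbon undefined) | COC(O[Al](CC(C)C)CC(C)C)[C@H](CO[Si](C(C)C)(C(C)C)C(C)C)Oc1c(OC)cc(C2OCCO2)cc1OC | intermediate
10 | (S)-2-[4-(1,3-dioxolan-2-yl)-2,6-dimethoxyphenoxy]-3-[(triisopropylsilyl)oxy]propanal | O=C[C@H](CO[Si](C(C)C)(C(C)C)C(C)C)Oc1c(OC)cc(C2OCCO2)cc1OC | intermediate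
11 | (1R,2S)-1-[4-(benzyloxy)-3-methoxyphenyl]-2-[4-(1,3-dioxolan-2-yl)-2,6-dimethoxyphenoxy]-3-[(triisopropylsilyl)oxy]propan-1-ol | COc1cc([C@@H](O)[C@H](CO[Si](C(C)C)(C(C)C)C(C)C)Oc2c(OC)cc(C3OCCO3)cc2OC)ccc1OCc1ccccc1 | intermediate
12 | 4-{[(1R,2S)-1-[4-(benzyloxy)-3-methoxyphenyl]-1-hydroxy-3-[(triisopropylsilyl)oxy]propan-2-yl]oxy}-3,5-dimethoxybenzaldehyde | COc1cc([C@@H](O)[C@H](CO[Si](C(C)C)(C(C)C)C(C)C)Oc2c(OC)cc(C=O)cc2OC)ccc1OCc1ccccc1 | intermediate
13 | 4-{[(1R,2S)-1-[4-(benzyloxy)-3-methoxyphenyl]-1-[(tert-butyldimethylsilyl)oxy]-3-[(triisopropylsilyl)oxy]propan-2-yl]oxy}-3,5-dimethoxybenzaldehyde | COc1cc([C@@H](O[Si](C)(C)C(C)(C)C)[C@H](CO[Si](C(C)C)(C(C)C)C(C)C)Oc2c(OC)cc(C=O)cc2OC)ccc1OCc1ccccc1 | intermediate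
14 | 2',4',6'-trihydroxyacetophenone | CC(=O)c1c(O)cc(O)cc1O | starting material
15 | 1-[2,4-bis(benzyloxy)-6-hydroxyphenyl]ethan-1-one | CC(=O)c1c(O)cc(OCc2ccccc2)cc1OCc1ccccc1 | intermediate
16 | aldol adduct of 13 and 15: 1-[2,4-bis(benzyloxy)-6-hydroxyphenyl]-3-hydroxy-3-(ring B of 13)propan-1-one (formed in the flask, not isolated; new carbinol centre undefined) | COc1cc([C@@H](O[Si](C)(C)C(C)(C)C)[C@H](CO[Si](C(C)C)(C(C)C)C(C)C)Oc2c(OC)cc(C(O)CC(=O)c3c(O)cc(OCc4ccccc4)cc3OCc3ccccc3)cc2OC)ccc1OCc1ccccc1 | intermediate
17 | (E)-1-[2,4-bis(benzyloxy)-6-hydroxyphenyl]-3-(4-{[(1R,2S)-1-[4-(benzyloxy)-3-methoxyphenyl]-1-[(tert-butyldimethylsilyl)oxy]-3-[(triisopropylsilyl)oxy]propan-2-yl]oxy}-3,5-dimethoxyphenyl)prop-2-en-1-one | COc1cc([C@@H](O[Si](C)(C)C(C)(C)C)[C@H](CO[Si](C(C)C)(C(C)C)C(C)C)Oc2c(OC)cc(/C=C/C(=O)c3c(O)cc(OCc4ccccc4)cc3OCc3ccccc3)cc2OC)ccc1OCc1ccccc1 | intermediate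
18 | 5,7-bis(benzyloxy)-2-(4-{[(1R,2S)-1-[4-(benzyloxy)-3-methoxyphenyl]-1-[(tert-butyldimethylsilyl)oxy]-3-[(triisopropylsilyl)oxy]propan-2-yl]oxy}-3,5-dimethoxyphenyl)chroman-4-one (formed in the flask, not isolated; C2 of the chromanone undefined) | COc1cc([C@@H](O[Si](C)(C)C(C)(C)C)[C@H](CO[Si](C(C)C)(C(C)C)C(C)C)Oc2c(OC)cc(C3CC(=O)c4c(OCc5ccccc5)cc(OCc5ccccc5)cc4O3)cc2OC)ccc1OCc1ccccc1 | intermediate
19 | 5,7-bis(benzyloxy)-2-(4-{[(1R,2S)-1-[4-(benzyloxy)-3-methoxyphenyl]-1-[(tert-butyldimethylsilyl)oxy]-3-[(triisopropylsilyl)oxy]propan-2-yl]oxy}-3,5-dimethoxyphenyl)-4H-chromen-4-one | COc1cc([C@@H](O[Si](C)(C)C(C)(C)C)[C@H](CO[Si](C(C)C)(C(C)C)C(C)C)Oc2c(OC)cc(-c3cc(=O)c4c(OCc5ccccc5)cc(OCc5ccccc5)cc4o3)cc2OC)ccc1OCc1ccccc1 | intermediate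
20 | 5,7-bis(benzyloxy)-2-(4-{[(1R,2S)-1-[4-(benzyloxy)-3-methoxyphenyl]-1,3-dihydroxypropan-2-yl]oxy}-3,5-dimethoxyphenyl)-4H-chromen-4-one | COc1cc([C@@H](O)[C@H](CO)Oc2c(OC)cc(-c3cc(=O)c4c(OCc5ccccc5)cc(OCc5ccccc5)cc4o3)cc2OC)ccc1OCc1ccccc1 | intermediate
21 | (2S,3R)-3-[4-(benzyloxy)-3-methoxyphenyl]-2-{4-[5,7-bis(benzyloxy)-4-oxo-4H-chromen-2-yl]-2,6-dimethoxyphenoxy}-3-hydroxypropyl acetate | COc1cc([C@@H](O)[C@H](COC(C)=O)Oc2c(OC)cc(-c3cc(=O)c4c(OCc5ccccc5)cc(OCc5ccccc5)cc4o3)cc2OC)ccc1OCc1ccccc1 | intermediate
22 | (2S,3R)-2-[4-(5,7-dihydroxy-4-oxo-4H-chromen-2-yl)-2,6-dimethoxyphenoxy]-3-hydroxy-3-(4-hydroxy-3-methoxyphenyl)propyl acetate | COc1cc([C@@H](O)[C@H](COC(C)=O)Oc2c(OC)cc(-c3cc(=O)c4c(O)cc(O)cc4o3)cc2OC)ccc1O | target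

## Step count and least certain steps

Total: 15 steps, counting the preparation of Grignard reagent 8. Longest linear sequence: 12 steps from 1 to 22 (steps 1, 2, 4, 6, 7, 8, 9, 11, 12, 13, 14, 15). Steps 3, 5 and 10 are side branches.

**Step 7 (key step).** The addition may run in part through a magnesium chelate between the carbonyl oxygen and the aryloxy oxygen, helped by an ortho methoxy group, which would erode or reverse the facial selectivity. The aldehyde may also lose configurational purity at C8 by enolisation before it is consumed. The fallback sets out from ester 6 and avoids the aldehyde. Ester 6 is treated with N,O-dimethylhydroxylamine hydrochloride and (CH3)2CHMgCl (THF, −20 °C) to give the Weinreb amide (S)-2-[4-(1,3-dioxolan-2-yl)-2,6-dimethoxyphenoxy]-N-methoxy-N-methyl-3-[(triisopropylsilyl)oxy]propanamide F1. Addition of Grignard reagent 8 then gives the aryl ketone (S)-1-[4-(benzyloxy)-3-methoxyphenyl]-2-[4-(1,3-dioxolan-2-yl)-2,6-dimethoxyphenoxy]-3-[(triisopropylsilyl)oxy]propan-1-one F2. Reduction with Zn(BH4)2 in diethyl ether at −30 °C uses the chelate instead of fighting it: zinc bridges the ketone and aryloxy oxygens and hydride enters from the side of the C8 hydrogen. This should give the erythro alcohol and return to the route at 11. F2 is also reached by Dess–Martin oxidation of a poorly selective batch of 11, so such material is not lost.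

**Step 12.** Hydrogen iodide formed in the catalytic cycle at 120 °C may ionise the C7–O bond, causing epimerisation or oxidation at C7 by the sulfoxide, and may strip silyl groups or the peri benzyl group. Loss of protecting groups alone is harmless, since they are removed later anyway. The fallback avoids oxidant and hydrogen iodide altogether and sets out from aldehyde 13 by a Baker–Venkataraman sequence. Pinnick oxidation (NaClO2, NaH2PO4, 2-methyl-2-butene, t-BuOH/H2O) gives 4-{[(1R,2S)-1-[4-(benzyloxy)-3-methoxyphenyl]-1-[(tert-butyldimethylsilyl)oxy]-3-[(triisopropylsilyl)oxy]propan-2-yl]oxy}-3,5-dimethoxybenzoic acid F4. Carbodiimide/DMAP esterification with the free hydroxyl of 15 gives the 2-acetyl-3,5-bis(benzyloxy)phenyl ester of that acid F5. KOC(CH3)3 in THF moves the acyl group from oxygen to the acetyl carbon to give the 1-[2,4-bis(benzyloxy)-6-hydroxyphenyl]-3-aryl-propane-1,3-dione F6 (aryl = ring B of 13). Cyclodehydration with catalytic p-TsOH in toluene at 50 °C returns to the route at 19.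

**Step 4.** The oxygen of 5 is flanked by two methoxy groups, so etherification may be slow and the activated alcohol may be intercepted by the hydrazide or left unconsumed. The fallback sets out from 3, which is converted (trifluoromethanesulfonic anhydride, 2,6-lutidine, CH2Cl2, −78 °C) into methyl (R)-2-{[(trifluoromethyl)sulfonyl]oxy}-3-[(triisopropylsilyl)oxy]propanoate F3. Displacement by phenol 5 with K2CO3 in acetonitrile (−20 °C to rt) is a plain SN2 reaction with inversion and returns to the route at 6.

**Step 14.** Acylation may not stop at O9 and may also reach O7, and the acetyl group may migrate from O9 to O7 during isolation if base is present. The fallback replaces reagent control by enzyme control. Diol 20 is treated with vinyl acetate and immobilised lipase B from Candida antarctica in THF/toluene at 40 °C; the active site accepts only the primary hydroxyl. It returns to the route at 21 and makes no new compound.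

Further compounds
F1 | step 7 | (S)-2-[4-(1,3-dioxolan-2-yl)-2,6-dimethoxyphenoxy]-N-methoxy-N-methyl-3-[(triisopropylsilyl)oxy]propanamide | CON(C)C(=O)[C@@H](Oc1c(OC)cc(C2OCCO2)cc1OC)CO[Si](C(C)C)(C(C)C)C(C)C
F2 | step 7 | (S)-1-[4-(benzyloxy)-3-methoxyphenyl]-2-[4-(1,3-dioxolan-2-yl)-2,6-dimethoxyphenoxy]-3-[(triisopropylsilyl)oxy]propan-1-one | COc1cc(C(=O)[C@H](CO[Si](C(C)C)(C(C)C)C(C)C)Oc2c(OC)cc(C3OCCO3)cc2OC)ccc1OCc1ccccc1
F3 | step 4 | methyl (R)-2-{[(trifluoromethyl)sulfonyl]oxy}-3-[(triisopropylsilyl)oxy]propanoate | COC(=O)[C@H](OS(=O)(=O)C(F)(F)F)CO[Si](C(C)C)(C(C)C)C(C)C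
F4 | step 12 | 4-{[(1R,2S)-1-[4-(benzyloxy)-3-methoxyphenyl]-1-[(tert-butyldimethylsilyl)oxy]-3-[(triisopropylsilyl)oxy]propan-2-yl]oxy}-3,5-dimethoxybenzoic acid | COc1cc([C@@H](O[Si](C)(C)C(C)(C)C)[C@H](CO[Si](C(C)C)(C(C)C)C(C)C)Oc2c(OC)cc(C(=O)O)cc2OC)ccc1OCc1ccccc1
F5 | step 12 | 2-acetyl-3,5-bis(benzyloxy)phenyl 4-{[(1R,2S)-1-[4-(benzyloxy)-3-methoxyphenyl]-1-[(tert-butyldimethylsilyl)oxy]-3-[(triisopropylsilyl)oxy]propan-2-yl]oxy}-3,5-dimethoxybenzoate | COc1cc([C@@H](O[Si](C)(C)C(C)(C)C)[C@H](CO[Si](C(C)C)(C(C)C)C(C)C)Oc2c(OC)cc(C(=O)Oc3cc(OCc4ccccc4)cc(OCc4ccccc4)c3C(C)=O)cc2OC)ccc1OCc1ccccc1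
F6 | step 12 | 1-[2,4-bis(benzyloxy)-6-hydroxyphenyl]-3-(4-{[(1R,2S)-1-[4-(benzyloxy)-3-methoxyphenyl]-1-[(tert-butyldimethylsilyl)oxy]-3-[(triisopropylsilyl)oxy]propan-2-yl]oxy}-3,5-dimethoxyphenyl)propane-1,3-dione | COc1cc([C@@H](O[Si](C)(C)C(C)(C)C)[C@H](CO[Si](C(C)C)(C(C)C)C(C)C)Oc2c(OC)cc(C(=O)CC(=O)c3c(O)cc(OCc4ccccc4)cc3OCc3ccccc3)cc2OC)ccc1OCc1ccccc1
F0 | step 14 | none | none
A1 | alternative 1 | 5,7-bis(benzyloxy)-2-(4-{[(4R,5S)-4-[4-(benzyloxy)-3-methoxyphenyl]-2,2-dimethyl-1,3-dioxan-5-yl]oxy}-3,5-dimethoxyphenyl)-4H-chromen-4-one | COc1cc([C@H]2OC(C)(C)OC[C@@H]2Oc2c(OC)cc(-c3cc(=O)c4c(OCc5ccccc5)cc(OCc5ccccc5)cc4o3)cc2OC)ccc1OCc1ccccc1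
A2 | alternative 1 | (4R,5S)-4-[4-(benzyloxy)-3-methoxyphenyl]-2,2-dimethyl-1,3-dioxan-5-ol | COc1cc([C@H]2OC(C)(C)OC[C@@H]2O)ccc1OCc1ccccc1
A3 | alternative 1 | 5,7-bis(benzyloxy)-2-(4-bromo-3,5-dimethoxyphenyl)-4H-chromen-4-one | COc1cc(-c2cc(=O)c3c(OCc4ccccc4)cc(OCc4ccccc4)cc3o2)cc(OC)c1Br
A4 | alternative 2 | (2S,3R)-2-{4-[5,7-bis(benzyloxy)-4-oxo-4H-chromen-2-yl]-2,6-dimethoxyphenoxy}-3-hydroxy-3-{3-methoxy-4-[(triisopropylsilyl)oxy]phenyl}propyl acetate | COc1cc([C@@H](O)[C@H](COC(C)=O)Oc2c(OC)cc(-c3cc(=O)c4c(OCc5ccccc5)cc(OCc5ccccc5)cc4o3)cc2OC)ccc1O[Si](C(C)C)(C(C)C)C(C)C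
A5 | alternative 2 | (R)-2-{4-[5,7-bis(benzyloxy)-4-oxo-4H-chromen-2-yl]-2,6-dimethoxyphenoxy}-3-{3-methoxy-4-[(triisopropylsilyl)oxy]phenyl}propyl acetate | COc1cc(C[C@H](COC(C)=O)Oc2c(OC)cc(-c3cc(=O)c4c(OCc5ccccc5)cc(OCc5ccccc5)cc4o3)cc2OC)ccc1O[Si](C(C)C)(C(C)C)C(C)C
A6 | alternative 3 | (S)-4-benzyl-3-[(2R,3R)-3-[4-(benzyloxy)-3-methoxyphenyl]-2-{4-[5,7-bis(benzyloxy)-4-oxo-4H-chromen-2-yl]-2,6-dimethoxyphenoxy}-3-hydroxypropanoyl]oxazolidin-2-one | COc1cc([C@@H](O)[C@H](C(=O)N2[C@@H](Cc3ccccc3)COC2=O)Oc2c(OC)cc(-c3cc(=O)c4c(OCc5ccccc5)cc(OCc5ccccc5)cc4o3)cc2OC)ccc1OCc1ccccc1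
A7 | alternative 3 | (S)-4-benzyl-3-(2-{4-[5,7-bis(benzyloxy)-4-oxo-4H-chromen-2-yl]-2,6-dimethoxyphenoxy}acetyl)oxazolidin-2-one | COc1cc(-c2cc(=O)c3c(OCc4ccccc4)cc(OCc4ccccc4)cc3o2)cc(OC)c1OCC(=O)N1[C@@H](Cc2ccccc2)COC1=O
A8 | alternative 3 | 4-(benzyloxy)-3-methoxybenzaldehyde | COc1cc(C=O)ccc1OCc1ccccc1
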